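**Retrosynthetic overview**

- The benzylic ester C–O bond is cut last but one, giving a phenol-silylated (S)-carbinol and (Z)-2-(angeloyloxymethyl)but-2-enoic acid; the phenol is unmasked in the final step.
- The strategy rests on the phenolic oxygen on aromatic C3 of the single benzene ring. It is meta to C1, which carries the (S)-CH(O-acyl)Et carbon, and ortho to the C4 methoxy group. In a 3,4-dimethoxyphenyl carbinol this is the only ring C–H that the branched benzylic carbon does not flank, so the C3–O bond is made there by iridium C–H borylation and oxidation.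
- The carbinol stereocentre comes from asymmetric transfer hydrogenation of 3,4-dimethoxypropiophenone.
- The acid is cut at the angelate C–O bond and at the alkene–carboxyl C–C bond (carbonylation of (Z)-2-iodobut-2-en-1-ol, whose geometry comes from α-iodination of crotonaldehyde).
- No ring is formed; the benzene ring is bought with the ketone.

Key step: step 2

Remark: commercial crotonaldehyde is taken as the (E)-isomer and commercial angelic acid as (Z)-2-methylbut-2-enoic acid; the acid half of the target is not assumed to be purchasable and is made in steps 4 to 8.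

**Route**

Step 1
Reactants: 1 1-(3,4-dimethoxyphenyl)propan-1-one
Product: 2 (1S)-1-(3,4-dimethoxyphenyl)propan-1-ol
Conditions: RuCl(p-cymene)[(S,S)-TsDPEN] (1 mol%), HCO2H/Et3N (5:2), 40 °C
Reagents that add atoms: none
Why: Noyori–Ikariya asymmetric transfer hydrogenation, in which the divalent ruthenium hydride and its NH ligand deliver hydride and proton through a six-membered outer-sphere transition state with the aryl group next to the p-cymene ring, so that the (S,S)-ligand should give the (S)-carbinol as it does for acetophenone and propiophenone.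

Step 2
Reactants: 2 (1S)-1-(3,4-dimethoxyphenyl)propan-1-ol
Product: 5 (1S)-1-(3-hydroxy-4,5-dimethoxyphenyl)propan-1-ol, via pinacol borate ester 3 (not isolated), via ring-borylated pinacol borate ester 4 (not isolated)
Conditions: HBpin (1.1 equiv), [Ir(OMe)(cod)]2 (2.5 mol%), 3,4,7,8-tetramethyl-1,10-phenanthroline (5 mol%), THF, rt; then B2pin2 (1.5 equiv), 80 °C; then aq NaOH, 30% H2O2, 0 °C to rt; Na2S2O3, NH4Cl work-up
Reagents that add atoms: hydrogen peroxide, OO
Why: Pinacolborane first converts the hydroxyl into borate 3 with loss of H2, which removes the acidic proton and enlarges the benzylic substituent. The active catalyst is a phenanthroline-bound iridium tris(boryl) complex (trivalent iridium) that inserts into the most accessible ring C–H bond and releases aryl boronate 4 by C–B reductive elimination; hydroperoxide then adds to boron, the aryl group migrates from boron to oxygen at the same ring carbon, and the O–B borate is hydrolysed back to the carbinol. The closest known reaction type is the one-flask iridium-catalysed arene C–H borylation and oxidation to phenols. No ring is closed and no stereocentre is formed, and the benzylic centre set in step 1 has no bond that reacts under these conditions. The step needs regioselectivity among three ring C–H bonds: H-2 lies between the side chain and the 3-methoxy group, H-6 is ortho to the branched CH(OBpin)Et carbon, and only H-5, ortho to the small methoxy group on C4 and acidified by it, stays open. Because every C–H has an ortho neighbour and the ring is electron-rich, heating and the electron-rich tetramethylphenanthroline ligand are used.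

Step 3
Reactants: 5 (1S)-1-(3-hydroxy-4,5-dimethoxyphenyl)propan-1-ol
Product: 6 (1S)-1-{3-[(tert-butyldimethylsilyl)oxy]-4,5-dimethoxyphenyl}propan-1-ol
Conditions: TBSCl (1.05 equiv), imidazole, CH2Cl2, 0 °C
Reagents that add atoms: tert-butyldimethylsilyl chloride, CC(C)(C)[Si](C)(C)Cl
Why: Chemoselective O-silylation, since the phenol is more acidic and less hindered than the secondary benzylic alcohol and should take up one equivalent of silyl chloride first.

Step 4
Reactants: 7 (E)-but-2-enal (crotonaldehyde)
Product: 8 (Z)-2-iodobut-2-enal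
Conditions: I2, K2CO3, DMAP (cat.), THF/H2O (1:1), rt
Reagents that add atoms: iodine, II
Why: α-Iodination of an enal by a Morita–Baylis–Hillman-type addition–elimination, in which DMAP adds to C3, the enolate is iodinated at C2 and loss of DMAP restores the alkene with the methyl group trans to the formyl group, which is the (Z)-iodoenal.

Step 5
Reactants: 8 (Z)-2-iodobut-2-enal
Product: 9 (Z)-2-iodobut-2-en-1-ol
Conditions: NaBH4, MeOH, 0 °C
Reagents that add atoms: none
Why: Borohydride 1,2-reduction of the aldehyde, which leaves the alkenyl iodide and the alkene geometry untouched at 0 °C.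

Step 6
Reactants: 9 (Z)-2-iodobut-2-en-1-ol
Product: 10 4-methoxybenzyl (2Z)-2-(hydroxymethyl)but-2-enoate
Conditions: PdCl2(PPh3)2 (5 mol%), CO (1 atm), 4-methoxybenzyl alcohol (4 equiv), Et3N, DMF, 60 °C
Reagents that add atoms: carbon monoxide, [C-]#[O+]; 4-methoxybenzyl alcohol, COc1ccc(CO)cc1
Why: Palladium-catalysed alkoxycarbonylation (Heck carbonylation), in which zerovalent palladium inserts into the C–I bond with retention of alkene geometry, CO inserts, and the acylpalladium is captured by the excess primary benzylic alcohol rather than by the internal hydroxyl, which could only close a strained four-membered lactone.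

Step 7
Reactants: 10 4-methoxybenzyl (2Z)-2-(hydroxymethyl)but-2-enoate; 11 angelic acid, (Z)-2-methylbut-2-enoic acid
Product: 13 4-methoxybenzyl (2Z)-2-({[(2Z)-2-methylbut-2-enoyl]oxy}methyl)but-2-enoate, via angelic 2,4,6-trichlorobenzoic mixed anhydride 12 (not isolated)
Conditions: 11, 2,4,6-Cl3C6H2COCl, Et3N, toluene, rt; then 10, 70 °C
Reagents that add atoms: none
Why: Yamaguchi-type mixed-anhydride esterification run without a nucleophilic catalyst, in which the primary alcohol attacks the less hindered angeloyl carbonyl of 12 and the absence of DMAP avoids the addition–elimination that turns angelates into tiglates.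

Step 8
Reactants: 13 4-methoxybenzyl (2Z)-2-({[(2Z)-2-methylbut-2-enoyl]oxy}methyl)but-2-enoate
Product: 14 (2Z)-2-({[(2Z)-2-methylbut-2-enoyl]oxy}methyl)but-2-enoic acid
Conditions: TFA/CH2Cl2 (1:4), anisole, 0 °C
Reagents that add atoms: none
Why: Acidolysis of a 4-methoxybenzyl ester, in which the stabilised 4-methoxybenzyl cation leaves and is trapped by anisole (Friedel–Crafts alkylation) while the two conjugated esters, which cannot ionise in this way, and both Z-alkenes should remain.

Step 9
Reactants: 6 (1S)-1-{3-[(tert-butyldimethylsilyl)oxy]-4,5-dimethoxyphenyl}propan-1-ol; 14 (2Z)-2-({[(2Z)-2-methylbut-2-enoyl]oxy}methyl)but-2-enoic acid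
Product: 16 (1S)-1-{3-[(tert-butyldimethylsilyl)oxy]-4,5-dimethoxyphenyl}propyl (2Z)-2-({[(2Z)-2-methylbut-2-enoyl]oxy}methyl)but-2-enoate, via 2,4,6-trichlorobenzoic mixed anhydride 15 (not isolated)
Conditions: 14 (1.3 equiv), 2,4,6-Cl3C6H2COCl, Et3N, toluene, rt; then 6, 70 °C
Reagents that add atoms: none
Why: Yamaguchi-type esterification in which the secondary benzylic hydroxyl attacks the enoyl carbonyl of 15, so the C–O bond at the stereocentre is not broken and the (S)-configuration is retained, while leaving out nucleophilic amines protects the Z-enoate and the allylic angelate.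

Step 10
Reactants: 16 (1S)-1-{3-[(tert-butyldimethylsilyl)oxy]-4,5-dimethoxyphenyl}propyl (2Z)-2-({[(2Z)-2-methylbut-2-enoyl]oxy}methyl)but-2-enoate
Product: 17 (1S)-1-(3-hydroxy-4,5-dimethoxyphenyl)propyl (2Z)-2-({[(2Z)-2-methylbut-2-enoyl]oxy}methyl)but-2-enoate (target)
Conditions: Bu4NF, AcOH (1:1), THF, 0 °C
Reagents that add atoms: none
Why: Fluoride cleavage of an aryl silyl ether driven by Si–F bond formation, buffered with acetic acid so that the phenoxide is protonated at once and neither ester is attacked.

**Compound list**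

1 | 1-(3,4-dimethoxyphenyl)propan-1-one | CCC(=O)c1ccc(OC)c(OC)c1 | starting material
2 | (1S)-1-(3,4-dimethoxyphenyl)propan-1-ol | O[C@@H](CC)c1ccc(OC)c(OC)c1 | intermediate
3 | 2-{[(1S)-1-(3,4-dimethoxyphenyl)propyl]oxy}-4,4,5,5-tetramethyl-1,3,2-dioxaborolane | CC1(C)OB(O[C@@H](CC)c2ccc(OC)c(OC)c2)OC1(C)C | intermediate (not isolated)
4 | 2-{2,3-dimethoxy-5-[(1S)-1-(pinacolboryloxy)propyl]phenyl}-4,4,5,5-tetramethyl-1,3,2-dioxaborolane | CC1(C)OB(O[C@@H](CC)c2cc(OC)c(OC)c(B3OC(C)(C)C(C)(C)O3)c2)OC1(C)C | intermediate (not isolated)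
5 | (1S)-1-(3-hydroxy-4,5-dimethoxyphenyl)propan-1-ol | O[C@@H](CC)c1cc(O)c(OC)c(OC)c1 | intermediate
6 | (1S)-1-{3-[(tert-butyldimethylsilyl)oxy]-4,5-dimethoxyphenyl}propan-1-ol | O[C@@H](CC)c1cc(O[Si](C)(C)C(C)(C)C)c(OC)c(OC)c1 | intermediate
7 | (E)-but-2-enal | C/C=C/C=O | starting material
8 | (Z)-2-iodobut-2-enal | C/C=C(\I)C=O | intermediate
9 | (Z)-2-iodobut-2-en-1-ol | C/C=C(\I)CO | intermediate
10 | 4-methoxybenzyl (2Z)-2-(hydroxymethyl)but-2-enoate | OC/C(=C/C)C(=O)OCc1ccc(OC)cc1 | intermediate
11 | angelic acid, (Z)-2-methylbut-2-enoic acid | C/C=C(/C)C(=O)O | starting material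
12 | (Z)-2-methylbut-2-enoic 2,4,6-trichlorobenzoic anhydride | C/C=C(/C)C(=O)OC(=O)c1c(Cl)cc(Cl)cc1Cl | intermediate (not isolated)
13 | 4-methoxybenzyl (2Z)-2-({[(2Z)-2-methylbut-2-enoyl]oxy}methyl)but-2-enoate | C/C=C(/C)C(=O)OC/C(=C/C)C(=O)OCc1ccc(OC)cc1 | intermediate
14 | (2Z)-2-({[(2Z)-2-methylbut-2-enoyl]oxy}methyl)but-2-enoic acid | C/C=C(/C)C(=O)OC/C(=C/C)C(=O)O | intermediate
15 | (2Z)-2-({[(2Z)-2-methylbut-2-enoyl]oxy}methyl)but-2-enoic 2,4,6-trichlorobenzoic anhydride | C/C=C(/C)C(=O)OC/C(=C/C)C(=O)OC(=O)c1c(Cl)cc(Cl)cc1Cl | intermediate (not isolated)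
16 | (1S)-1-{3-[(tert-butyldimethylsilyl)oxy]-4,5-dimethoxyphenyl}propyl (2Z)-2-({[(2Z)-2-methylbut-2-enoyl]oxy}methyl)but-2-enoate | C/C=C(/C)C(=O)OC/C(=C/C)C(=O)O[C@@H](CC)c1cc(O[Si](C)(C)C(C)(C)C)c(OC)c(OC)c1 | intermediate
17 | (1S)-1-(3-hydroxy-4,5-dimethoxyphenyl)propyl (2Z)-2-({[(2Z)-2-methylbut-2-enoyl]oxy}methyl)but-2-enoate | C/C=C(/C)C(=O)OC/C(=C/C)C(=O)O[C@@H](CC)c1cc(O)c(OC)c(OC)c1 | target

**Step count**

Total steps: 10. Longest linear sequence: 7 steps (steps 4 to 10, from crotonaldehyde); the aryl branch is steps 1 to 3.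

**Steps most likely to fail**

1. Step 2. The C–H activation may be slow or may also occur ortho to the side chain or twice on the ring, and the electron-rich phenol may be over-oxidised during the peroxide stage.
Fallback, setting out from 2 and returning at 5: regiocontrol is handed to methoxy-directed lithiation. Compound 2 would be silylated with TIPSOTf and 2,6-lutidine to triisopropyl{[(1S)-1-(3,4-dimethoxyphenyl)propyl]oxy}silane F1. Treatment with n-BuLi and TMEDA in Et2O at 0 °C should metalate the ring ortho to the C4 methoxy oxygen, the site between the C3 methoxy group and the bulky silyloxyalkyl group being shielded, to give the aryllithium F2. Quenching with B(OMe)3 would give the dimethyl arylboronate F3, and NaOH/H2O2 the silyl-protected phenol F4. Bu4NF in THF would then remove the silyl group and give 5.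

2. Step 9. The activated Z-enoyl unit may isomerise to the E-isomer by reversible conjugate addition, the allylic angelate may be displaced, or acylation of the hindered secondary alcohol may stall.
Fallback, setting out from 1 and returning at 16: the ester is made with the carboxylate as nucleophile, so that the acid is never activated at its carbonyl. Ketone 1 would be reduced with RuCl(p-cymene)[(R,R)-TsDPEN] in HCO2H/Et3N to (1R)-1-(3,4-dimethoxyphenyl)propan-1-ol F5. The conditions of step 2 would take F5 through the pinacol borate ester F6 and the ring-borylated borate ester F7 to (1R)-1-(3-hydroxy-4,5-dimethoxyphenyl)propan-1-ol F8. TBSCl and imidazole would give the (1R)-configured phenol silyl ether F9. A Mitsunobu reaction of F9 with acid 14 (PPh3 and DIAD premixed, THF, 0 °C) should displace the activated hydroxyl with inversion and give 16.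

3. Step 6. The acylpalladium may be captured by the substrate's own hydroxyl, leading to lactone or oligoester formation, or the iodide may be lost by protodeiodination.
Fallback, setting out from 9 and returning at 10: the carboxyl carbon is brought in by an organolithium instead of by palladium. Compound 9 would be deprotonated with n-BuLi (1 equiv) and exchanged with t-BuLi (2 equiv) in Et2O at −78 °C to the dilithio alkoxide–alkenyllithium F10, which keeps the alkene geometry. CO2 would give (2Z)-2-(hydroxymethyl)but-2-enoic acid F11. O-Alkylation of its carboxylate with 4-methoxybenzyl chloride and Cs2CO3 in DMF, which does not activate the carbonyl, would give 10.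

**Further compounds**

F1 | step 2 | triisopropyl{[(1S)-1-(3,4-dimethoxyphenyl)propyl]oxy}silane | CC(C)[Si](O[C@@H](CC)c1ccc(OC)c(OC)c1)(C(C)C)C(C)C
F2 | step 2 | {2,3-dimethoxy-5-[(1S)-1-(triisopropylsilyloxy)propyl]phenyl}lithium | CC(C)[Si](O[C@@H](CC)c1cc(OC)c(OC)c([Li])c1)(C(C)C)C(C)C
F3 | step 2 | dimethyl {2,3-dimethoxy-5-[(1S)-1-(triisopropylsilyloxy)propyl]phenyl}boronate | CC(C)[Si](O[C@@H](CC)c1cc(OC)c(OC)c(B(OC)OC)c1)(C(C)C)C(C)C
F4 | step 2 | 2,3-dimethoxy-5-[(1S)-1-(triisopropylsilyloxy)propyl]phenol | CC(C)[Si](O[C@@H](CC)c1cc(O)c(OC)c(OC)c1)(C(C)C)C(C)C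
F5 | step 9 | (1R)-1-(3,4-dimethoxyphenyl)propan-1-ol | O[C@H](CC)c1ccc(OC)c(OC)c1
F6 | step 9 | 2-{[(1R)-1-(3,4-dimethoxyphenyl)propyl]oxy}-4,4,5,5-tetramethyl-1,3,2-dioxaborolane | CC1(C)OB(O[C@H](CC)c2ccc(OC)c(OC)c2)OC1(C)C
F7 | step 9 | 2-{2,3-dimethoxy-5-[(1R)-1-(pinacolboryloxy)propyl]phenyl}-4,4,5,5-tetramethyl-1,3,2-dioxaborolane | CC1(C)OB(O[C@H](CC)c2cc(OC)c(OC)c(B3OC(C)(C)C(C)(C)O3)c2)OC1(C)C
F8 | step 9 | (1R)-1-(3-hydroxy-4,5-dimethoxyphenyl)propan-1-ol | O[C@H](CC)c1cc(O)c(OC)c(OC)c1
F9 | step 9 | (1R)-1-{3-[(tert-butyldimethylsilyl)oxy]-4,5-dimethoxyphenyl}propan-1-ol | O[C@H](CC)c1cc(O[Si](C)(C)C(C)(C)C)c(OC)c(OC)c1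
F10 | step 6 | lithium (E)-2-lithiobut-2-en-1-olate | C/C=C(\[Li])CO[Li]
F11 | step 6 | (2Z)-2-(hydroxymethyl)but-2-enoic acid | C/C=C(/CO)C(=O)O
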